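Numbering (drimane): ring A = C1–C5 and C10 (C3=O, gem-dimethyl C4). Ring B = C5–C10 (C7=C8, CH3 on C8, C11H2–OAr on C9, CH3 on C10). The SMILES encodes a cis-decalin with H-5, CH3-10 and H-9 on one face, called β here.
Retrosynthesis: C3=O ⇒ C3–OH; cut C11–OAr (Mitsunobu); C9–H/C11–O ⇒ C9=C11 ⇒ C9 ketone; C7–H ⇒ C7 enol triflate ⇒ 1,3-dione 14. C7=C8 and C5–C10 are then cut together ⇒ monocyclic keto lactone 12 ⇒ ring-closing metathesis, acrylation, C3–C4 (reverse prenylation), C10–C1 (allylation).
Enabling feature: in ring B the C7=C8 bond lies opposite the fusion bond C5–C10, so the ring falls into C8–C9–C10 and C5–C6–C7. With C9 as a ketone, C8 and C10 are its two α-carbons (1,3-bis-nucleophile) and C5=C6–C7(=O)O is a 1,3-bis-electrophile. The C3 oxygen, 1,3 to C5 across C4, can hold C7 as an α,β-unsaturated δ-lactone (temporary ring).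
Forward: the chain C12–C8–C9–C10–C1–C2–C3 comes first, then C4/C5, then the lactone. One base-triggered Michael/Dieckmann cascade closes ring A, then ring B, and opens the lactone. C7–O is then removed, C11 is added at C9, the coumarin is attached, and C3 is oxidised last.
Stereochemistry: C3 comes from a catalytic asymmetric reverse prenylation. C3 sets C5 through the bridge geometry, the second ring closure selects C10 (cis fusion), and convex-face hydroboration sets C9. The C3 centre is then erased.

Key step: step 6

Assumption: the SMILES is taken literally (cis-fused decalin as described above), and in step 3 the SEGPHOS antipode written is taken to be the one that gives the (R)-carbinol; this is to be checked on 9, and the other antipode is used otherwise.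

Step 1
Reactants: 1 pentan-3-one; 2 allyl bromide
Product: 4 4-methylhept-6-en-3-one (racemic), via lithium enolate 3 (not isolated)
Conditions: LiN(i-Pr)2, THF, −78 °C; then 2, −78 °C to 0 °C
Reagents that add atoms: none
Why: Enolate alkylation (SN2) of a symmetrical ketone with a reactive allylic halide joins C10–C1, and the C10 centre may stay racemic because it is enolised again in step 6.

Step 2
Reactants: 4 4-methylhept-6-en-3-one
Product: 6 7-hydroxy-4-methylheptan-3-one, via catechol boronate 5 (not isolated)
Conditions: catecholborane, RhCl(PPh3)3 (2 mol %), THF, rt; then NaOH, H2O2, 0 °C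
Reagents that add atoms: hydrogen peroxide, OO; catecholborane, B1Oc2ccccc2O1 (its atoms stay only in 5)
Why: Rhodium-catalysed hydroboration followed by oxidation, in which the catalysed addition of catecholborane to a terminal alkene is faster than its uncatalysed attack on a ketone, so the anti-Markovnikov primary alcohol forms with the C9 ketone intact.

Step 3
Reactants: 6 7-hydroxy-4-methylheptan-3-one; 7 3-methylbuta-1,2-diene
Product: 9 (7R)-7-hydroxy-4,8,8-trimethyldec-9-en-3-one (mixture of C4 epimers), via keto aldehyde 8 (not isolated)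
Conditions: (η3-allyl)Ir[(R)-SEGPHOS](κ2-C,O-4-chloro-3-nitrobenzoate) (5 mol %), 7 (4 equiv), toluene, 60 °C, sealed tube
Reagents that add atoms: none
Why: Iridium-catalysed transfer-hydrogenative carbonyl reverse prenylation, in which dehydrogenation of 6 gives aldehyde 8 and an iridium hydride, hydrometalation of the allene gives a prenyl-iridium species that adds through its tertiary terminus in a closed chair transition state (C3–C4 bond and gem-dimethyl carbon made together), the chiral bisphosphine sets (R)-C3, the ketone is not attacked, and the aldol-prone 1,5-keto aldehyde never accumulates.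

Step 4
Reactants: 9 (7R)-7-hydroxy-4,8,8-trimethyldec-9-en-3-one; 10 acryloyl chloride
Product: 11 (4R)-3,3,7-trimethyl-8-oxodec-1-en-4-yl prop-2-enoate
Conditions: i-Pr2NEt, DMAP (cat.), CH2Cl2, 0 °C to rt
Reagents that add atoms: none
Why: DMAP-catalysed O-acylation with a small, reactive acid chloride esterifies the hindered carbinol and brings in C6 and C7 without touching the C3–O bond.

Step 5
Reactants: 11 (4R)-3,3,7-trimethyl-8-oxodec-1-en-4-yl prop-2-enoate
Product: 12 (6R)-5,5-dimethyl-6-(3-methyl-4-oxohexyl)-5,6-dihydro-2H-pyran-2-one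
Conditions: RuCl2(H2IMes)(=CH-C6H4-2-O-i-Pr) (second-generation Hoveyda–Grubbs catalyst, 5 mol %), toluene, 0.005 M, 80 °C
Reagents that add atoms: none
Why: Ring-closing metathesis of an acrylate with a monosubstituted alkene gives the ring-(Z) α,β-unsaturated δ-lactone, helped by the gem-dimethyl group (Thorpe–Ingold effect) and driven by loss of ethene.

Step 6
Reactants: 12 (6R)-5,5-dimethyl-6-(3-methyl-4-oxohexyl)-5,6-dihydro-2H-pyran-2-one
Product: 14 (4aR,6R,8aS)-3,6-dihydroxy-2,5,5,8a-tetramethyl-4a,5,6,7,8,8a-hexahydronaphthalen-1(4H)-one (enol form of the cis-fused hydroxy 1,3-dione), via bridged keto lactone 13 (not isolated)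
Conditions: KOt-Bu (3 equiv), THF/t-BuOH, 0.01 M, 0 °C to 60 °C; then 1 M HCl to pH 3
Reagents that add atoms: none
Why: KOt-Bu reversibly enolises the C9 ketone, the C10 enolate adds to C5 of the unsaturated lactone (Michael addition, ring A closed 6-(enolexo)-exo-trig) to give 13, and after proton transfer the C8 enolate acylates at the lactone carbonyl C7 (Dieckmann/Claisen condensation, ring B closed 6-(enolendo)-exo-trig), so that the C3 alkoxide leaves and the 1,3-dione is drained as its enolate, whose enol form carries the C7=C8 double bond. The closest known reaction type is the consecutive Michael–Claisen [3+3] annulation of ketone enolates with α,β-unsaturated esters that gives cyclohexane-1,3-diones (dimedone-type synthesis), run here in a doubly intramolecular way. C5 is set by C3, because the tether C2–C1–C10 can reach C5 only on the lactone face that carries it, so the C3–O and C5–C6 bonds end 1,3-cis (diaxial) on ring A. C10 is set by the second closure: both C10 epimers of 13 can form and interconvert by retro-Michael reaction, but only the one with the propanoyl group cis (gauche) to C6 can reach C7, the other holding the two arms anti-diaxial, so only the cis-fused decalin with CH3-10 and H-5 on one face is drained. The needed regioselectivity (C10 and not C8 in the first bond, 1,4 and not 1,2) follows from ring size (six against eight atoms) and from the reversibility of every step before the final deprotonation, while quaternary C4 rules out γ-deprotonation of the lactone and high dilution suppresses intermolecular addition.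

Step 7
Reactants: 14 enol form of the cis-fused hydroxy 1,3-dione
Product: 15 (4aR,6R,8aS)-6-hydroxy-2,5,5,8a-tetramethyl-3-(trifluoromethylsulfonyloxy)-4a,5,6,7,8,8a-hexahydronaphthalen-1(4H)-one
Conditions: PhNTf2, Et3N, CH2Cl2, 0 °C to rt
Reagents that add atoms: N-phenylbis(trifluoromethanesulfonimide), O=S(=O)(N(c1ccccc1)S(=O)(=O)C(F)(F)F)C(F)(F)F
Why: O-Sulfonylation of a vinylogous acid, in which the mild base ionises only the acidic 1,3-dione, triflyl transfer goes to the less shielded oxygen on C7 (the C9 oxygen is flanked by quaternary C10), and the neutral, hindered C3 hydroxyl does not react with the triflimide.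

Step 8
Reactants: 15 C7 enol triflate
Product: 16 (4aR,6R,8aS)-6-hydroxy-2,5,5,8a-tetramethyl-4a,5,6,7,8,8a-hexahydronaphthalen-1(4H)-one
Conditions: Pd(OAc)2 (5 mol %), PPh3 (10 mol %), HCO2H, Et3N, DMF, 60 °C
Reagents that add atoms: none
Why: Palladium-catalysed formate hydrogenolysis of an enol triflate, in which oxidative addition to zerovalent palladium, decarboxylation of the formate complex and C–H reductive elimination replace C7–O by C7–H and leave C7=C8 in place.

Step 9
Reactants: 16 cis-fused hydroxy enone
Product: 17 (2R,4aS,8aS)-1,1,4a,6-tetramethyl-5-methylidene-1,2,3,4,4a,5,8,8a-octahydronaphthalen-2-ol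
Conditions: Ph3PCH3Br, KOt-Bu (4 equiv each), toluene, 90 °C
Reagents that add atoms: methyltriphenylphosphonium bromide, C[P+](c1ccccc1)(c1ccccc1)c1ccccc1.[Br-]
Why: Wittig methylenation, feasible because the C9 ketone has no α-hydrogen (C10 quaternary, C8 sp2), so the small ylide in excess at raised temperature can add despite the shielding, one equivalent being held by the hydroxyl group.

Step 10
Reactants: 17 semicyclic diene
Product: 19 (2R,4aS,5R,8aS)-5-(hydroxymethyl)-1,1,4a,6-tetramethyl-1,2,3,4,4a,5,8,8a-octahydronaphthalen-2-ol, via bis-boron adduct 18 (not isolated)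
Conditions: 9-BBN (3 equiv), THF, rt to 50 °C; then NaOH, H2O2, 0 °C to rt
Reagents that add atoms: hydrogen peroxide, OO; 9-borabicyclo[3.3.1]nonane, B1C2CCCC1CCC2 (its atoms stay only in 18)
Why: Hydroboration–oxidation, in which the bulky dialkylborane adds to the exocyclic 1,1-disubstituted C9=C11 bond (boron on terminal C11) faster than to trisubstituted C7=C8, and from the convex β face because ring A with the C4 methyl groups is folded under the α face, so hydrogen arrives on C9 syn to CH3-10 and C11 ends α as in the target.

Step 11
Reactants: 19 diol; 20 umbelliferone (7-hydroxy-2H-chromen-2-one)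
Product: 21 7-{[(1R,4aS,6R,8aS)-6-hydroxy-2,5,5,8a-tetramethyl-1,4,4a,5,6,7,8,8a-octahydronaphthalen-1-yl]methoxy}-2H-chromen-2-one
Conditions: PPh3, DIAD, THF, 0 °C to rt
Reagents that add atoms: none
Why: Mitsunobu etherification, in which the acidic phenol displaces the alkoxyphosphonium ion of the primary C11 alcohol (SN2, no stereocentre touched) while the secondary neopentyl C3 hydroxyl is too hindered to be substituted.

Step 12
Reactants: 21 hydroxy ether
Product: 22 7-{[(1R,4aS,8aS)-2,5,5,8a-tetramethyl-6-oxo-1,4,4a,5,6,7,8,8a-octahydronaphthalen-1-yl]methoxy}-2H-chromen-2-one (target)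
Conditions: Dess–Martin periodinane, CH2Cl2, rt
Reagents that add atoms: none
Why: Dess–Martin oxidation under neutral conditions turns the C3 carbinol into the ketone without touching the coumarin, the aryl ether or C7=C8, and removes the auxiliary stereocentre.

Compound list
1 | pentan-3-one | CCC(=O)CC | starting material
2 | allyl bromide | C=CCBr | starting material
3 | lithium pent-2-en-3-olate (formed in the flask) | CC=C([O-])CC.[Li+] | intermediate
4 | 4-methylhept-6-en-3-one (racemic) | CCC(=O)C(C)CC=C | intermediate
5 | 2-(4-methyl-5-oxoheptyl)-1,3,2-benzodioxaborole (formed in the flask) | CCC(=O)C(C)CCCB1Oc2ccccc2O1 | intermediate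
6 | 7-hydroxy-4-methylheptan-3-one | CCC(=O)C(C)CCCO | intermediate
7 | 3-methylbuta-1,2-diene | CC(C)=C=C | starting material
8 | 4-methyl-5-oxoheptanal (formed in the flask) | CCC(=O)C(C)CCC=O | intermediate
9 | (7R)-7-hydroxy-4,8,8-trimethyldec-9-en-3-one | CCC(=O)C(C)CC[C@@H](O)C(C)(C)C=C | intermediate
10 | acryloyl chloride | C=CC(=O)Cl | starting material
11 | (4R)-3,3,7-trimethyl-8-oxodec-1-en-4-yl prop-2-enoate | CCC(=O)C(C)CC[C@@H](OC(=O)C=C)C(C)(C)C=C | intermediate
12 | (6R)-5,5-dimethyl-6-(3-methyl-4-oxohexyl)-5,6-dihydro-2H-pyran-2-one | CCC(=O)C(C)CC[C@H]1OC(=O)C=CC1(C)C | intermediate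
13 | (1R,5R,6S)-6,9,9-trimethyl-6-propanoyl-2-oxabicyclo[3.3.1]nonan-3-one (formed in the flask) | CCC(=O)[C@@]1(C)CC[C@H]2OC(=O)C[C@@H]1C2(C)C | intermediate
14 | (4aR,6R,8aS)-3,6-dihydroxy-2,5,5,8a-tetramethyl-4a,5,6,7,8,8a-hexahydronaphthalen-1(4H)-one (enol of the 1,3-dione) | CC1=C(O)C[C@@H]2C(C)(C)[C@H](O)CC[C@]2(C)C1=O | intermediate
15 | (4aR,6R,8aS)-6-hydroxy-2,5,5,8a-tetramethyl-3-(trifluoromethylsulfonyloxy)-4a,5,6,7,8,8a-hexahydronaphthalen-1(4H)-one | CC1=C(OS(=O)(=O)C(F)(F)F)C[C@@H]2C(C)(C)[C@H](O)CC[C@]2(C)C1=O | intermediate
16 | (4aR,6R,8aS)-6-hydroxy-2,5,5,8a-tetramethyl-4a,5,6,7,8,8a-hexahydronaphthalen-1(4H)-one | CC1=CC[C@@H]2C(C)(C)[C@H](O)CC[C@]2(C)C1=O | intermediate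
17 | (2R,4aS,8aS)-1,1,4a,6-tetramethyl-5-methylidene-1,2,3,4,4a,5,8,8a-octahydronaphthalen-2-ol | CC1=CC[C@@H]2C(C)(C)[C@H](O)CC[C@]2(C)C1=C | intermediate
18 | C11 9-BBN alkylborane of 17, C3 oxygen as 9-BBN borinate, H-9 β (formed in the flask) | CC1=CC[C@@H]2C(C)(C)[C@H](OB3C4CCCC3CCC4)CC[C@]2(C)[C@@H]1CB5C6CCCC5CCC6 | intermediate
19 | (2R,4aS,5R,8aS)-5-(hydroxymethyl)-1,1,4a,6-tetramethyl-1,2,3,4,4a,5,8,8a-octahydronaphthalen-2-ol | CC1=CC[C@@H]2C(C)(C)[C@H](O)CC[C@]2(C)[C@@H]1CO | intermediate
20 | umbelliferone (7-hydroxy-2H-chromen-2-one) | Oc1ccc2ccc(=O)oc2c1 | starting material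
21 | 7-{[(1R,4aS,6R,8aS)-6-hydroxy-2,5,5,8a-tetramethyl-1,4,4a,5,6,7,8,8a-octahydronaphthalen-1-yl]methoxy}-2H-chromen-2-one | CC1=CC[C@@H]2C(C)(C)[C@H](O)CC[C@]2(C)[C@@H]1COc1ccc2ccc(=O)oc2c1 | intermediate
22 | 7-{[(1R,4aS,8aS)-2,5,5,8a-tetramethyl-6-oxo-1,4,4a,5,6,7,8,8a-octahydronaphthalen-1-yl]methoxy}-2H-chromen-2-one | CC1=CC[C@@H]2C(C)(C)C(=O)CC[C@]2(C)[C@@H]1COc1ccc2ccc(=O)oc2c1 | target

Total step count: 12. Longest linear sequence: 12 steps (from 1).

Steps most likely to fail

Risk at step 6. The Michael closure that joins quaternary C10 to neopentyl C5 may be slow or lie on the side of the open form. Intermolecular conjugate addition or alkoxide cleavage of the lactone could then take over before the Dieckmann closure drains the equilibrium.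
- The fallback sets out from 12 and comes back at 14.
- 12 is silylated under equilibrating conditions (Me3SiOTf, Et3N, CH2Cl2, reflux) to the tetrasubstituted enol ether (6R)-5,5-dimethyl-6-[3-methyl-4-(trimethylsilyloxy)hex-3-en-1-yl]-5,6-dihydro-2H-pyran-2-one F1. The unproductive regioisomer returns to 12 on hydrolysis.
- A TiCl4-promoted intramolecular Mukaiyama–Michael addition (CH2Cl2, −78 °C) forms C5–C10 irreversibly and gives isolated 13.
- 13 is then closed in a separate Dieckmann condensation (KOt-Bu, THF/t-BuOH) to 14. The base also interconverts the C10 epimers by retro-Michael reaction.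

Risk at step 10. Addition of the bulky borane to the C9=C11 bond, which lies between quaternary C10 and the C8 methyl group, may be sluggish. Attack on C7=C8 or erosion of facial selectivity could then compete.
- The fallback sets out from 16, bypasses 17 and comes back at 19.
- Dimethylsulfonium methylide (Me3SI, NaH, DMSO/THF, 0 °C; Corey–Chaykovsky epoxidation) should add 1,2 to the C9 ketone from the convex β face. This gives the vinyl oxirane F2, the C9 spiro-epoxide of 16 with the oxirane oxygen α and C11 β.
- Palladium-catalysed formate hydrogenolysis of the alkenyl oxirane follows (Pd2(dba)3, PBu3, HCO2H, Et3N, dioxane, rt).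
- Zerovalent palladium ionises the C9–O bond anti to the oxygen, from the β face. Hydride is then passed from the metal to the more substituted allyl terminus C9 on that same face. The net inversion places H-9 β and leaves C7=C8 and C11–OH as in 19.

Risk at step 11. Substitution at the β-branched, homoallylic C11 may be slower than loss of the alkoxyphosphonium group by elimination of the allylic H-9, which would lead back to the diene.
- The fallback sets out from 19 and comes back at 21.
- The aryl–oxygen bond is made instead of the alkyl–oxygen bond. This is a palladium-catalysed C–O coupling of the primary alcohol of 19 with commercial 7-bromo-2H-chromen-2-one (Pd2(dba)3, t-BuBrettPhos, Cs2CO3, toluene, 90 °C).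
- The C11–O bond is never activated, and the hindered C3 hydroxyl should not couple.

Further compounds
F1 | step 6 | (6R)-5,5-dimethyl-6-[3-methyl-4-(trimethylsilyloxy)hex-3-en-1-yl]-5,6-dihydro-2H-pyran-2-one | CCC(O[Si](C)(C)C)=C(C)CC[C@H]1OC(=O)C=CC1(C)C
F2 | step 10 | C9 spiro-oxirane of 16 (oxirane oxygen α, C11 β; 6-hydroxy-2,5,5,8a-tetramethyl-4a,5,6,7,8,8a-hexahydro-4H-spiro[naphthalene-1,2'-oxirane]) | CC1=CC[C@@H]2C(C)(C)[C@H](O)CC[C@]2(C)[C@@]13CO3
F0 | step 11 | none | none
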